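What is left in gamma at its last reading, 35.1 mM of Sbt, still has 105 h to run before the time asked of delta, which has the same charge.

| setting | gamma | zeta | theta | delta |
|---|---|---|---|---|
| Sbt | 150 mM | 75.0 mM | 150 mM | 150 mM |
| Ptn | 225 mM | 225 mM | 110 mM | 225 mM |
| time |  |  |  | 160 h |

| run | time / h | [Sbt] / mM |
|---|---|---|
| gamma run | 7.9 | 86.1 |
| gamma run | 16 | 68.6 |
| gamma run | 24 | 57.5 |
| gamma run | 31 | 50.5 |
| gamma run | 39 | 44.4 |
| gamma run | 47 | 40.2 |
| gamma run | 55 | 35.1 |
| zeta run | 7.9 | 40.9 |
| zeta run | 16 | 32.1 |
| zeta run | 24 | 26.6 |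
| zeta run | 31 | 22.6 |
| zeta run | 39 | 18.5 |
| zeta run | 47 | 16.1 |
| zeta run | 55 | 15.0 |
| theta run | 7.9 | 102.2 |
| theta run | 16 | 84.7 |
| theta run | 24 | 71.7 |
| theta run | 31 | 63.4 |
| theta run | 39 | 56.9 |
| theta run | 47 | 51.5 |
| theta run | 55 | 45.6 |

(readings scatter by 0.4 mM)

- reaction order in [Ptn] at the outset, round the charge of the gamma run, defined at two percent of the Sbt turned into Pdt
- reaction order in [Sbt] at the outset, round the charge of the gamma run, defined at two percent of the Sbt turned into Pdt (one fixed amount of Pdt, the same in the runs compared)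
- Sbt in the delta run at 160 h, as a share of the Sbt charged

- Overall: Sbt + Ptn -> Pdt.
- Constant volume, constant temperature.
- An order is taken over about fifteen percent of the charge, up and down.

Does that leftover keep falling, and at what pace? Start with theta. Why theta? Because Ptn is its limiting reagent, 110 mM against 150 mM of Sbt.

If each Sbt lost took one Ptn, what would theta hold? 23.4 mM of Ptn at 31 h, and 5.60 mM at 55 h.

And the slope of ln[Sbt]? In theta it reads 0.0135 h⁻¹ early in that stretch and 0.0152 h⁻¹ late, nearly constant. A loss paid for in Ptn would slow as that remainder shrank, so Sbt appears to have a way out that needs no Ptn. Over the whole stretch theta reads 0.0137 h⁻¹. Call this fractional loss of Sbt per hour, late in a run, the tail constant.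

The weak spot: does it fit gamma? Gamma's slope over the same stretch reads 0.0152 h⁻¹, a little steeper. Yet the same subtraction leaves gamma 110 mM of Ptn against 5.60 mM in theta. So gamma's Ptn seems to be going somewhere besides Sbt.

Your number? Frozen over the remaining time, the tail constant takes gamma's leftover to 5.53% of the charge, and that is my estimate for delta at 160 h.

The forecast gives orders of 0.8 in Ptn and 0.95 in Sbt. For delta it gives 12.5%, higher than my figure, on these grounds: “Extending the late slope, about 0.6 per ln t”.

The steps behind the flask:

    Sbt + Ptn → Pdt (0.7128 L mol⁻¹ h⁻¹)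
    2 Ptn → X (0.9936 L mol⁻¹ h⁻¹)
    Sbt → G (0.01253 h⁻¹)

Delta ends at 5.84% of its Sbt charged, 0.31 percentage points above the frozen tail, with orders of 1.0 in Ptn and 1.1 in Sbt. At delta's charge, the first half-life of Ptn by its self-reaction to X alone is 2.24 h, shorter than the time asked. Frozen from zeta's reading of 22.6 mM at 31 h, the tail constant gives 16.3 mM at 55 h, and zeta reads 15.0 mM.

(The numbers in the tables were generated by integration for substances that don't exist; scatter was added.)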